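**Retrosynthetic overview**
- The exocyclic methylene is installed last, by Stiles carboxylation and decarboxylative Mannich methylenation of the saturated trans-lactone diacid.
- That diacid comes from a lactone N-acyloxazolidinone by peroxide removal of the auxiliary and acid cleavage of a tert-butyl ester.
- The key C–C bond (oxolane C2–C3) is made by an Evans syn boron aldol between a succinate imide and tert-butyl 16-oxohexadecanoate. The only ring, the γ-lactone, closes in the same operation (new OH onto the succinate methyl ester), and the syn aldol becomes the trans lactone.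
- The imide comes from (S)-4-benzyloxazolidin-2-one and methyl succinyl chloride. The aldehyde comes from hexadecanedioic acid mono-tert-butyl ester by borane reduction and oxidation.

Assumption: 16-(tert-butoxy)-16-oxohexadecanoic acid (hexadecanedioic acid mono-tert-butyl ester, the bulk building block of the insulin degludec side chain) counts as a cheap commercial starting material.

Target configuration read from the SMILES: (2R,3S)-2-(14-carboxytetradecyl)-4-methylidene-5-oxooxolane-3-carboxylic acid, a trans lactone with 14 CH2 groups between the ring and the terminal CO2H.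

**Step 1**
Reactants: 1 (4S)-4-benzyl-1,3-oxazolidin-2-one; 2 methyl 4-chloro-4-oxobutanoate
Product: 3 methyl 4-[(4S)-4-benzyl-2-oxo-1,3-oxazolidin-3-yl]-4-oxobutanoate
Conditions: n-BuLi (1.0 equiv), THF, −78 °C; then 2 (1.1 equiv), −78 → 0 °C
Reagents that add atoms: none
Why: N-acylation of the deprotonated carbamate nitrogen by the acid chloride, which is far more electrophilic than the methyl ester, is the standard loading of an Evans auxiliary and touches no stereocentre.

**Step 2**
Reactants: 4 16-(tert-butoxy)-16-oxohexadecanoic acid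
Product: 5 tert-butyl 16-hydroxyhexadecanoate
Conditions: BH3·THF (1.5 equiv), THF, 0 °C → rt; MeOH quench
Reagents that add atoms: none
Why: Chemoselective borane reduction, since BH3 reduces a free carboxylic acid much faster than an ester and so leaves the hindered tert-butyl ester untouched.

**Step 3**
Reactants: 5 tert-butyl 16-hydroxyhexadecanoate
Product: 6 tert-butyl 16-oxohexadecanoate
Conditions: TEMPO (10 mol%), PhI(OAc)2 (1.1 equiv), CH2Cl2, rt; used promptly
Reagents that add atoms: none
Why: TEMPO/PhI(OAc)2 oxidation (oxoammonium catalysis) stops cleanly at the aldehyde for an unhindered primary alcohol and is mild enough for the tert-butyl ester.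

**Step 4**
Reactants: 3 methyl 4-[(4S)-4-benzyl-2-oxo-1,3-oxazolidin-3-yl]-4-oxobutanoate; 6 tert-butyl 16-oxohexadecanoate
Product: 9 tert-butyl 15-[(2R,3S)-3-{[(4S)-4-benzyl-2-oxo-1,3-oxazolidin-3-yl]carbonyl}-5-oxooxolan-2-yl]pentadecanoate, via boron enolate 7 (not isolated), via syn-aldol adduct 8 (not isolated)
Conditions: Bu2BOTf (1.2 equiv), i-Pr2NEt (1.4 equiv), CH2Cl2, 0 °C; then 6, −78 → 0 °C; pH 7 buffer/MeOH/30% H2O2, 0 °C; crude with PPTS (5 mol%), CH2Cl2, rt
Reagents that add atoms: none
Why: Evans syn aldol through a Zimmerman–Traxler chair, in which boron enolises only the imide to the (Z)-enolate 7, the aldehyde adds on the face away from the benzyl group to set both new stereocentres (3S,4R) in 8, and 5-exo attack of the new hydroxyl on the methyl ester then closes the γ-lactone so that the syn aldol becomes the trans-(2R,3S) lactone.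

**Step 5**
Reactants: 9 tert-butyl 15-[(2R,3S)-3-{[(4S)-4-benzyl-2-oxo-1,3-oxazolidin-3-yl]carbonyl}-5-oxooxolan-2-yl]pentadecanoate
Product: 11 (2R,3S)-2-(15-tert-butoxy-15-oxopentadecyl)-5-oxooxolane-3-carboxylic acid, via peroxy acid 10 (not isolated)
Conditions: LiOH·H2O (2 equiv), 30% H2O2 (5 equiv), THF/H2O 3:1, 0 °C; aq. Na2SO3; 1 M HCl to pH 2
Reagents that add atoms: hydrogen peroxide, OO
Why: Evans LiOOH cleavage, in which the small, highly nucleophilic hydroperoxide attacks the exocyclic imide carbonyl selectively, sulfite reduces peroxy acid 10 to the acid, any opened lactone recloses on acidification, and the non-acidic carboxylate α-stereocentre and the tert-butyl ester are unaffected.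

**Step 6**
Reactants: 11 (2R,3S)-2-(15-tert-butoxy-15-oxopentadecyl)-5-oxooxolane-3-carboxylic acid
Product: 12 (2R,3S)-2-(14-carboxytetradecyl)-5-oxooxolane-3-carboxylic acid
Conditions: TFA/CH2Cl2 1:1, rt, 3 h; evaporate, recrystallise
Reagents that add atoms: none
Why: Acidolysis of the tert-butyl ester (E1 loss of isobutene) is clean on a saturated lactone acid and frees the terminal acid before the sensitive methylene group exists.

**Step 7**
Reactants: 12 (2R,3S)-2-(14-carboxytetradecyl)-5-oxooxolane-3-carboxylic acid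
Product: 13 (2R,3S)-2-(14-carboxytetradecyl)-5-oxooxolane-3,4-dicarboxylic acid (C4 epimer mixture, used crude)
Conditions: methyl magnesium carbonate (2 M in DMF, ca. 40 equiv), 135 °C, 60 h, N2; then ice-cold 6 M HCl/EtOAc
Reagents that add atoms: methyl magnesium carbonate (Stiles' reagent), COC(=O)O[Mg]OC
Why: Stiles carboxylation, in which only the lactone α-CH2 is acidic enough (both carboxylate α-positions are inert) and magnesium chelation of the new β-dicarbonyl unit drives the reaction, the new C4 stereocentre being an irrelevant epimer mixture that is destroyed in step 8.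

**Step 8**
Reactants: 13 (2R,3S)-2-(14-carboxytetradecyl)-5-oxooxolane-3,4-dicarboxylic acid
Product: 15 (2R,3S)-2-(14-carboxytetradecyl)-4-methylidene-5-oxooxolane-3-carboxylic acid (target), via Mannich adduct 14 (not isolated)
Conditions: 37% aq. HCHO, PhNHMe, NaOAc, AcOH, rt, 2–3 h; dilute HCl/EtOAc work-up, recrystallise
Reagents that add atoms: formaldehyde, C=O
Why: Decarboxylative Mannich methylenation, in which the malonic half-acid adds to the N-methylanilinium iminium of formaldehyde to give 14, which loses CO2 and N-methylaniline to leave the exocyclic alkene under mildly acidic conditions that do not epimerise C3 or isomerise the alkene into the ring.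

**Compound list**
1 | (4S)-4-benzyl-1,3-oxazolidin-2-one | O=C1OC[C@H](Cc2ccccc2)N1 | starting material
2 | methyl 4-chloro-4-oxobutanoate | COC(=O)CCC(=O)Cl | starting material
3 | methyl 4-[(4S)-4-benzyl-2-oxo-1,3-oxazolidin-3-yl]-4-oxobutanoate | COC(=O)CCC(=O)N1C(=O)OC[C@@H]1Cc1ccccc1 | intermediate
4 | 16-(tert-butoxy)-16-oxohexadecanoic acid | CC(C)(C)OC(=O)CCCCCCCCCCCCCCC(=O)O | starting material
5 | tert-butyl 16-hydroxyhexadecanoate | CC(C)(C)OC(=O)CCCCCCCCCCCCCCCO | intermediate
6 | tert-butyl 16-oxohexadecanoate | CC(C)(C)OC(=O)CCCCCCCCCCCCCCC=O | intermediate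
7 | methyl (3Z)-4-[(4S)-4-benzyl-2-oxo-1,3-oxazolidin-3-yl]-4-[(dibutylboranyl)oxy]but-3-enoate | COC(=O)C/C=C(\OB(CCCC)CCCC)N1C(=O)OC[C@@H]1Cc1ccccc1 | intermediate (not isolated)
8 | 19-tert-butyl 1-methyl (3S,4R)-3-{[(4S)-4-benzyl-2-oxo-1,3-oxazolidin-3-yl]carbonyl}-4-hydroxynonadecanedioate | COC(=O)C[C@H](C(=O)N1C(=O)OC[C@@H]1Cc1ccccc1)[C@H](O)CCCCCCCCCCCCCCC(=O)OC(C)(C)C | intermediate (not isolated)
9 | tert-butyl 15-[(2R,3S)-3-{[(4S)-4-benzyl-2-oxo-1,3-oxazolidin-3-yl]carbonyl}-5-oxooxolan-2-yl]pentadecanoate | C1C(=O)O[C@H](CCCCCCCCCCCCCCC(=O)OC(C)(C)C)[C@H]1C(=O)N2C(=O)OC[C@@H]2Cc3ccccc3 | intermediate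
10 | (2R,3S)-2-(15-tert-butoxy-15-oxopentadecyl)-5-oxooxolane-3-carboperoxoic acid | C1C(=O)O[C@H](CCCCCCCCCCCCCCC(=O)OC(C)(C)C)[C@H]1C(=O)OO | intermediate (not isolated)
11 | (2R,3S)-2-(15-tert-butoxy-15-oxopentadecyl)-5-oxooxolane-3-carboxylic acid | C1C(=O)O[C@H](CCCCCCCCCCCCCCC(=O)OC(C)(C)C)[C@H]1C(=O)O | intermediate
12 | (2R,3S)-2-(14-carboxytetradecyl)-5-oxooxolane-3-carboxylic acid | C1C(=O)O[C@H](CCCCCCCCCCCCCCC(=O)O)[C@H]1C(=O)O | intermediate
13 | (2R,3S)-2-(14-carboxytetradecyl)-5-oxooxolane-3,4-dicarboxylic acid (C4 epimers) | OC(=O)C1C(=O)O[C@H](CCCCCCCCCCCCCCC(=O)O)[C@H]1C(=O)O | intermediate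
14 | (2R,3S)-2-(14-carboxytetradecyl)-4-{[methyl(phenyl)amino]methyl}-5-oxooxolane-3,4-dicarboxylic acid | CN(CC1(C(=O)O)C(=O)O[C@H](CCCCCCCCCCCCCCC(=O)O)[C@H]1C(=O)O)c1ccccc1 | intermediate (not isolated)
15 | (2R,3S)-2-(14-carboxytetradecyl)-4-methylidene-5-oxooxolane-3-carboxylic acid | C=C1C(=O)O[C@H](CCCCCCCCCCCCCCC(=O)O)[C@H]1C(=O)O | target

**Totals**
Total step count: 8. Longest linear sequence: 7 steps (4 → 5 → 6 → 9 → 11 → 12 → 13 → 15; the auxiliary branch 1 + 2 → 3 is one step).

**Steps most likely to fail, with fallbacks**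

Step 4 (aldol/lactonisation) is the main risk: enolisation on the ester side, modest diastereoselectivity with the functionalised succinate enolate, or incomplete ring closure. The fallback sets out from 1 and 6 and comes back at 9, and it masks the succinate CH2CO2Me arm as an allyl group. Compound 1 is acylated (n-BuLi, pent-4-enoyl chloride, THF, −78 °C) to (4S)-4-benzyl-3-(pent-4-enoyl)-1,3-oxazolidin-2-one F1. The same Bu2BOTf/i-Pr2NEt aldol with 6 then gives the stable, chromatographically purifiable syn adduct tert-butyl (16R,17S)-17-{[(4S)-4-benzyl-2-oxo-1,3-oxazolidin-3-yl]carbonyl}-16-hydroxyicos-19-enoate F2. Ozonolysis (O3, CH2Cl2/MeOH, −78 °C; Me2S) releases an aldehyde that closes onto the hydroxyl to give the lactol tert-butyl 15-[(2R,3S)-3-{[(4S)-4-benzyl-2-oxo-1,3-oxazolidin-3-yl]carbonyl}-5-hydroxyoxolan-2-yl]pentadecanoate F3. Oxidation of the lactol (TEMPO/PhI(OAc)2, CH2Cl2, rt) gives 9.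

Step 7 (Stiles carboxylation) needs long heating at 135 °C with a large excess of reagent, and the crude β-diacid can decarboxylate before step 8. The fallback sets out from 11 and comes back at 15, and it replaces carboxylation by an amine-oxide elimination. The dianion of 11 (LiHMDS 2.2 equiv, THF, −78 °C; only the lactone α-CH2 is enolised) is trapped with Eschenmoser's salt to give (2R,3S)-2-(15-tert-butoxy-15-oxopentadecyl)-4-[(dimethylamino)methyl]-5-oxooxolane-3-carboxylic acid F5. mCPBA (CH2Cl2, 0 °C → rt) gives 1-[(4S,5R)-5-(15-tert-butoxy-15-oxopentadecyl)-4-carboxy-2-oxooxolan-3-yl]-N,N-dimethylmethanamine N-oxide F6. This undergoes Cope elimination in the flask to (2R,3S)-2-(15-tert-butoxy-15-oxopentadecyl)-4-methylidene-5-oxooxolane-3-carboxylic acid F7. TFA/CH2Cl2 at rt then removes the tert-butyl ester to give 15.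

Step 5 (LiOOH cleavage) can suffer from attack at the lactone or the oxazolidinone carbonyl, and the long-chain carboxylate gives soapy work-ups. The fallback sets out from 9 and comes back at 11, and it swaps hydrolysis for transesterification and hydrogenolysis. Lithium benzyloxide (BnOH, n-BuLi, THF, −20 → 0 °C) converts 9 into benzyl (2R,3S)-2-(15-tert-butoxy-15-oxopentadecyl)-5-oxooxolane-3-carboxylate F4, which is separated from the auxiliary by chromatography. Hydrogenolysis (H2, 10% Pd/C, EtOAc, rt) then gives 11 with the tert-butyl ester intact.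

**Further compounds**
F1 | step 4 | (4S)-4-benzyl-3-(pent-4-enoyl)-1,3-oxazolidin-2-one | C=CCCC(=O)N1C(=O)OC[C@@H]1Cc1ccccc1
F2 | step 4 | tert-butyl (16R,17S)-17-{[(4S)-4-benzyl-2-oxo-1,3-oxazolidin-3-yl]carbonyl}-16-hydroxyicos-19-enoate | C=CC[C@H](C(=O)N1C(=O)OC[C@@H]1Cc1ccccc1)[C@H](O)CCCCCCCCCCCCCCC(=O)OC(C)(C)C
F3 | step 4 | tert-butyl 15-[(2R,3S)-3-{[(4S)-4-benzyl-2-oxo-1,3-oxazolidin-3-yl]carbonyl}-5-hydroxyoxolan-2-yl]pentadecanoate (anomer mixture) | C1C(O)O[C@H](CCCCCCCCCCCCCCC(=O)OC(C)(C)C)[C@H]1C(=O)N2C(=O)OC[C@@H]2Cc3ccccc3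
F4 | step 5 | benzyl (2R,3S)-2-(15-tert-butoxy-15-oxopentadecyl)-5-oxooxolane-3-carboxylate | C1C(=O)O[C@H](CCCCCCCCCCCCCCC(=O)OC(C)(C)C)[C@H]1C(=O)OCc2ccccc2
F5 | step 7 | (2R,3S)-2-(15-tert-butoxy-15-oxopentadecyl)-4-[(dimethylamino)methyl]-5-oxooxolane-3-carboxylic acid (C4 epimers) | CN(C)CC1C(=O)O[C@H](CCCCCCCCCCCCCCC(=O)OC(C)(C)C)[C@H]1C(=O)O
F6 | step 7 | 1-[(4S,5R)-5-(15-tert-butoxy-15-oxopentadecyl)-4-carboxy-2-oxooxolan-3-yl]-N,N-dimethylmethanamine N-oxide | C[N+](C)([O-])CC1C(=O)O[C@H](CCCCCCCCCCCCCCC(=O)OC(C)(C)C)[C@H]1C(=O)O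
F7 | step 7 | (2R,3S)-2-(15-tert-butoxy-15-oxopentadecyl)-4-methylidene-5-oxooxolane-3-carboxylic acid | C=C1C(=O)O[C@H](CCCCCCCCCCCCCCC(=O)OC(C)(C)C)[C@H]1C(=O)O
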